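## Retrosynthetic overview

1. Quinolin-4(1H)-one numbering is used: ring A is the carbocycle C4a–C5–C6–C7–C8–C8a, ring B the N-methoxy-4-pyridone N1–C2–C3–C4–C4a–C8a. The strategy rests on ring A: C8a, C4a and C5 are the carbonyl, α- and β-carbons of a cyclohex-2-enone, and C8 is its α′-carbon at the ketone level, carried as a dimethyl ketal.
2. Key disconnection: the C5–octyl and C4a–C4 bonds are made together. A copper-catalysed asymmetric conjugate addition of octylmagnesium bromide to 6,6-dimethoxycyclohex-2-en-1-one is followed by aldol capture of the enolate with methoxyacetaldehyde, which brings C4, C3 and the 3-OMe group.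
3. Ring B: the aldol is oxidised to the β-diketone, the C3–C2 bond is made by acetylating its dianion, and the resulting 1,3,5-triketone (C8a=O, C4=O, C2=O) is condensed with methoxyamine, N1 bonding to C8a and C2.
4. C8: ketal hydrolysis, catalyst-controlled transfer hydrogenation of the C8 ketone to the cis (8R) alcohol, then O-methylation.
5. Ring order: ring A is taken intact from cyclohexane-1,2-dione; ring B is closed in step 8. C5 is set in step 5 and C8 in step 10.

Key step: step 5

Assumption: the sense of induction of both chiral catalysts on these new substrates cannot be predicted with certainty. The route is written with the (R,SP) ferrocenyl diphosphine and the (R,R) ruthenium complex (the latter by analogy with 1-tetralone); the mirror-image ligand is used if a first run shows the opposite sense.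

## Route

Step 1
Reactants: 1 cyclohexane-1,2-dione
Product: 2 2,2-dimethoxycyclohexan-1-one
Conditions: HC(OMe)3 (1.1 equiv), MeOH, TsOH·H2O (2 mol %), 20 °C; Et3N quench, distillation
Reagents that add atoms: trimethyl orthoformate, COC(OC)OC; methanol, CO (solvent, exchanges methoxy groups with the orthoester)
Why: Acid-catalysed ketalisation driven by the orthoester as water scavenger: one carbonyl of the largely enolised 1,2-dione is converted into the dimethyl ketal, and the second ketalisation, at a carbonyl now flanked by a quaternary ketal carbon, is slow enough to be held back by the stoichiometry and the low temperature.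

Step 2
Reactants: 2 2,2-dimethoxycyclohexan-1-one
Product: 4 [(6,6-dimethoxycyclohex-1-en-1-yl)oxy]trimethylsilane, via lithium enolate 3 (not isolated)
Conditions: LiN(iPr)2 (1.1 equiv), THF, −78 °C; Me3SiCl (1.3 equiv), −78 → 0 °C; pentane, cold aqueous NaHCO3 wash
Reagents that add atoms: chlorotrimethylsilane, C[Si](C)(C)Cl
Why: Kinetic enolate formation and O-silylation: C2 is quaternary, so deprotonation can occur only at C6 and a single silyl enol ether is expected, while the basic conditions leave the ketal untouched.

Step 3
Reactants: 4 [(6,6-dimethoxycyclohex-1-en-1-yl)oxy]trimethylsilane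
Product: 5 6,6-dimethoxycyclohex-2-en-1-one
Conditions: Pd(OAc)2 (10 mol %), O2 (1 atm), DMSO, 25 °C
Reagents that add atoms: none
Why: Saegusa–Ito oxidation: divalent palladium converts the silyl enol ether into an oxa-π-allyl complex, β-hydride elimination releases the enone and O2 reoxidises the zerovalent palladium, and the double bond can only form between C2 and C3 because the other α-carbon is the ketal.

Step 4
Reactants: 6 1,1,2-trimethoxyethane
Product: 7 methoxyacetaldehyde
Conditions: 1 M aqueous HCl, 50 °C; NaCl saturation, continuous CH2Cl2 extraction, 4 Å molecular sieves, distillation; used at once as a tBuOMe solution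
Reagents that add atoms: water, O
Why: Acid-catalysed acetal hydrolysis, in which the acetal carbon becomes the aldehyde carbon with oxygen from water and the ether OMe is untouched; drying and distillation just before use are planned because the aldehyde hydrates and oligomerises on standing.

Step 5
Reactants: 5 6,6-dimethoxycyclohex-2-en-1-one; 8 octylmagnesium bromide (commercial 2.0 M solution in Et2O); 7 methoxyacetaldehyde
Product: 10 (2S,3S)-2-(1-hydroxy-2-methoxyethyl)-6,6-dimethoxy-3-octylcyclohexan-1-one (both carbinol epimers), via bromomagnesium enolate 9 (not isolated)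
Conditions: CuBr·SMe2 (5 mol %), (R)-1-[(SP)-2-(diphenylphosphino)ferrocenyl]ethyldicyclohexylphosphine (6 mol %), tBuOMe, −75 °C; 8 (1.2 equiv) added over 1 h; then 7 (2.5 equiv), −75 °C, 1 h; H2O/NH4Cl quench at −75 °C
Reagents that add atoms: none
Why: This is a copper-catalysed asymmetric conjugate addition of a Grignard reagent with aldol capture of the enolate, the closest known reaction type being the CuBr·SMe2/ferrocenyl diphosphine addition of alkylmagnesium bromides to cyclohex-2-enone with an aldehyde quench; the monovalent copper–diphosphine complex is alkylated by 8, binds the C2=C3 bond of 5 as a π-complex, passes through a trivalent copper alkyl at C3 and reductively eliminates the C3–octyl bond, leaving bromomagnesium enolate 9, which adds to 7. No ring is closed, since both new bonds (C3–octyl and C2–CHOH) are exocyclic to the preformed ring A. The C3 centre (S, octyl delivered to the Si face of the enone β-carbon) is set by the chiral diphosphine on copper, the C2 centre by the C3 octyl group, which sends the aldehyde to the opposite face (trans), and the carbinol centre is uncontrolled and is erased in step 6. The step needs 1,4- over 1,2-addition, which slow addition of 8 to the preformed copper complex in tBuOMe at −75 °C and the neopentyl-like shielding of the carbonyl by the C6 ketal should secure. It also needs a single enolate regioisomer, which is guaranteed because C6 carries no hydrogen. The low temperature and cold quench should keep the magnesium aldolate from retro-aldol cleavage or dehydration.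

Step 6
Reactants: 10 (2S,3S)-2-(1-hydroxy-2-methoxyethyl)-6,6-dimethoxy-3-octylcyclohexan-1-one
Product: 11 (3S)-6,6-dimethoxy-2-(methoxyacetyl)-3-octylcyclohexan-1-one (enol tautomers; C2 mobile)
Conditions: IBX (2-iodoxybenzoic acid, 1.5 equiv), EtOAc, 75 °C; filtration
Reagents that add atoms: none
Why: Oxidation of a β-hydroxy ketone to the β-diketone by IBX under neutral heterogeneous conditions, chosen to avoid retro-aldol cleavage and over-oxidation at the central carbon; both carbinol epimers converge, C2 becomes a mobile enol carbon and C3, which is not α to a carbonyl group, keeps its configuration.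

Step 7
Reactants: 11 (3S)-6,6-dimethoxy-2-(methoxyacetyl)-3-octylcyclohexan-1-one; 12 N-methoxy-N-methylacetamide
Product: 14 1-[(6S)-3,3-dimethoxy-6-octyl-2-oxocyclohexyl]-2-methoxybutane-1,3-dione (enol tautomers), via dilithium dianion 13 (not isolated)
Conditions: LiN(iPr)2 (2.3 equiv), THF, −78 → 0 °C; 12 (1.2 equiv), −78 → 0 °C; AcOH quench at −78 °C
Reagents that add atoms: none
Why: Acylation of a β-diketone dianion at its terminal carbon (Weinreb ketone synthesis on the acyl side): the first equivalent of base gives the central enolate, the second removes a proton from the methoxy-bearing CH2 (the only other α-position that carries hydrogen, the ring α′-carbon being the ketal), and the more basic terminal carbanion adds to the N-methoxy-N-methylamide, whose chelated tetrahedral adduct persists until the quench and thus prevents proton transfer from the product and double addition.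

Step 8
Reactants: 14 1-[(6S)-3,3-dimethoxy-6-octyl-2-oxocyclohexyl]-2-methoxybutane-1,3-dione; 15 O-methylhydroxylamine hydrochloride
Product: 17 (5S)-1,3,8,8-tetramethoxy-2-methyl-5-octyl-5,6,7,8-tetrahydroquinolin-4(1H)-one, via O-methyl oxime 16 (not isolated)
Conditions: 15 (1.1 equiv), NaOAc (1.2 equiv), EtOH, 25 → 78 °C; then AcOH (5 equiv), 78 °C
Reagents that add atoms: none
Why: Condensation of a 1,3,5-triketone with a primary nitrogen nucleophile to a 4-pyridone (the nitrogen counterpart of triketone-to-4-pyranone cyclodehydration): methoxyamine should condense first at the unhindered acetyl carbonyl, the nitrogen of oxime ether 16 (through its ene-hydroxylamine tautomer) then closes on the C8a carbonyl to a six-membered ring and loss of water makes ring B aromatic, the O-methyl group ruling out the isoxazole formation that hydroxylamine itself would allow and the buffered medium sparing the α-keto ketal.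

Step 9
Reactants: 17 (5S)-1,3,8,8-tetramethoxy-2-methyl-5-octyl-5,6,7,8-tetrahydroquinolin-4(1H)-one
Product: 18 (5S)-1,3-dimethoxy-2-methyl-5-octyl-6,7-dihydroquinoline-4,8(1H,5H)-dione
Conditions: 3 M aqueous HCl, THF, 50 °C
Reagents that add atoms: water, O
Why: Acid hydrolysis of the dimethyl ketal, for which fairly strong aqueous acid is planned because the oxocarbenium ion lies next to the electron-poor C8a of the protonated pyridone; the N–OMe and C3–OMe groups are stable to aqueous acid and C5 cannot epimerise, since enolisation of the new ketone toward C5 would break the aromatic ring B.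

Step 10
Reactants: 18 (5S)-1,3-dimethoxy-2-methyl-5-octyl-6,7-dihydroquinoline-4,8(1H,5H)-dione
Product: 19 (5S,8R)-8-hydroxy-1,3-dimethoxy-2-methyl-5-octyl-5,6,7,8-tetrahydroquinolin-4(1H)-one
Conditions: RuCl(p-cymene)[(R,R)-TsDPEN] (2 mol %; TsDPEN = N-tosyl-1,2-diphenylethane-1,2-diamine, bound as its monoanion), HCO2H/Et3N (5:2), CH2Cl2, 30 °C
Reagents that add atoms: none
Why: Noyori asymmetric transfer hydrogenation of a cyclic aryl-type ketone: ring B takes the place of the arene of 1-tetralone, whose CH/π contact with the p-cymene ligand fixes the orientation of the ketone in the six-membered hydride/proton transfer from the divalent ruthenium hydride, so the (R,R) catalyst should give the (8R) alcohol (cis to the octyl group) under catalyst control, the remote C5 centre having little say, and the vinylogous amide carbonyl C4 and the N–O bond are not reduced.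

Step 11
Reactants: 19 (5S,8R)-8-hydroxy-1,3-dimethoxy-2-methyl-5-octyl-5,6,7,8-tetrahydroquinolin-4(1H)-one
Product: 21 waltherione K ((5S,8R)-1,3,8-trimethoxy-2-methyl-5-octyl-5,6,7,8-tetrahydroquinolin-4(1H)-one), via sodium alkoxide 20 (not isolated)
Conditions: NaH (1.2 equiv), THF, 0 °C; MeI (3 equiv), 0 → 20 °C
Reagents that add atoms: iodomethane, CI
Why: Williamson ether synthesis: the secondary alkoxide 20 is methylated at oxygen by iodomethane without touching the C8–O bond, so the (8R) configuration is retained, and at 0 °C the much less nucleophilic pyridone carbonyl oxygen and the weakly acidic C2 methyl group should not react.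

## Compound list

1 | cyclohexane-1,2-dione | O=C1CCCCC1=O | starting material
2 | 2,2-dimethoxycyclohexan-1-one | COC1(OC)CCCCC1=O | intermediate
3 | lithium 6,6-dimethoxycyclohex-1-en-1-olate | COC1(OC)CCCC=C1O[Li] | intermediate
4 | [(6,6-dimethoxycyclohex-1-en-1-yl)oxy]trimethylsilane | COC1(OC)CCCC=C1O[Si](C)(C)C | intermediate
5 | 6,6-dimethoxycyclohex-2-en-1-one | COC1(OC)CCC=CC1=O | intermediate
6 | 1,1,2-trimethoxyethane | COCC(OC)OC | starting material
7 | methoxyacetaldehyde | COCC=O | intermediate
8 | octylmagnesium bromide | CCCCCCCC[Mg]Br | starting material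
9 | bromomagnesium (3S)-6,6-dimethoxy-3-octylcyclohex-1-en-1-olate | CCCCCCCC[C@H]1CCC(OC)(OC)C(O[Mg]Br)=C1 | intermediate
10 | (2S,3S)-2-(1-hydroxy-2-methoxyethyl)-6,6-dimethoxy-3-octylcyclohexan-1-one (both carbinol epimers) | CCCCCCCC[C@H]1CCC(OC)(OC)C(=O)[C@@H]1C(O)COC | intermediate
11 | (3S)-6,6-dimethoxy-2-(methoxyacetyl)-3-octylcyclohexan-1-one | CCCCCCCC[C@H]1CCC(OC)(OC)C(=O)C1C(=O)COC | intermediate
12 | N-methoxy-N-methylacetamide | CC(=O)N(C)OC | starting material
13 | dilithium 1-[(3S)-6,6-dimethoxy-2-oxido-3-octylcyclohex-1-en-1-yl]-2-methoxyethen-1-olate | CCCCCCCC[C@H]1CCC(OC)(OC)C(O[Li])=C1C(O[Li])=COC | intermediate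
14 | 1-[(6S)-3,3-dimethoxy-6-octyl-2-oxocyclohexyl]-2-methoxybutane-1,3-dione | CCCCCCCC[C@H]1CCC(OC)(OC)C(=O)C1C(=O)C(OC)C(C)=O | intermediate
15 | O-methylhydroxylamine hydrochloride | CON.Cl | starting material
16 | 1-[(6S)-3,3-dimethoxy-6-octyl-2-oxocyclohexyl]-2-methoxy-3-(methoxyimino)butan-1-one | CCCCCCCC[C@H]1CCC(OC)(OC)C(=O)C1C(=O)C(OC)C(C)=NOC | intermediate
17 | (5S)-1,3,8,8-tetramethoxy-2-methyl-5-octyl-5,6,7,8-tetrahydroquinolin-4(1H)-one | CCCCCCCC[C@H]1CCC(OC)(OC)c2c1c(=O)c(OC)c(C)n2OC | intermediate
18 | (5S)-1,3-dimethoxy-2-methyl-5-octyl-6,7-dihydroquinoline-4,8(1H,5H)-dione | CCCCCCCC[C@H]1CCC(=O)c2c1c(=O)c(OC)c(C)n2OC | intermediate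
19 | (5S,8R)-8-hydroxy-1,3-dimethoxy-2-methyl-5-octyl-5,6,7,8-tetrahydroquinolin-4(1H)-one | CCCCCCCC[C@H]1CC[C@@H](O)c2c1c(=O)c(OC)c(C)n2OC | intermediate
20 | sodium (5S,8R)-1,3-dimethoxy-2-methyl-5-octyl-4-oxo-1,4,5,6,7,8-hexahydroquinolin-8-olate | CCCCCCCC[C@H]1CC[C@@H](O[Na])c2c1c(=O)c(OC)c(C)n2OC | intermediate
21 | waltherione K, (5S,8R)-1,3,8-trimethoxy-2-methyl-5-octyl-5,6,7,8-tetrahydroquinolin-4(1H)-one | CCCCCCCC[C@H]1CC[C@@H](OC)c2c1c(=O)c(OC)c(C)n2OC | target

## Step count and risks

Total step count: 11.
Longest linear sequence: 10 steps (steps 1–3 and 5–11, from cyclohexane-1,2-dione); step 4 is a one-step side branch.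

Steps most likely to fail:

**Step 5.** The Grignard reagent may add directly to the ketal-activated carbonyl, the copper catalyst may discriminate the enone faces poorly on this α′,α′-dimethoxy substrate, or the aldolate may revert during the quench. The fallback sets out from 5 and separates the two bond formations.
- Copper-catalysed conjugate addition of commercial trioctylaluminium Al(C8H17)3 is run with copper thiophene-2-carboxylate Cu(O2CC4H3S) (monovalent copper, 2 mol %) and the phosphoramidite of (S)-1,1′-bi-2-naphthol and bis[(R)-1-phenylethyl]amine (4 mol %) in Et2O at −30 °C.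
- This should give the dioctylaluminium enolate dioctylaluminium (3S)-6,6-dimethoxy-3-octylcyclohex-1-en-1-olate F1, which is hydrolysed with cold aqueous NH4Cl to the ketone (5S)-2,2-dimethoxy-5-octylcyclohexan-1-one F2.
- F2 is deprotonated with LiN(iPr)2 in THF at −78 °C (only C6 carries α-hydrogens) to the lithium enolate lithium (3S)-6,6-dimethoxy-3-octylcyclohex-1-en-1-olate F3.
- F3 is added to 7 at −78 °C and quenched with AcOH; the fallback comes back to the route at 10.

**Step 8.** The condensation may stop at the open-chain oxime ether, because its sp2 nitrogen closes slowly on the hindered C8a carbonyl, or methoxyamine may condense at the central C4 carbonyl or twice. The fallback sets out from 14.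
- Acid-catalysed cyclodehydration (TsOH, HC(OMe)3, MeOH, 50 °C; the orthoester keeps C8 as its dimethyl ketal) should give the 4-pyranone (5S)-3,8,8-trimethoxy-2-methyl-5-octyl-5,6,7,8-tetrahydro-4H-chromen-4-one F4.
- Exchange of the ring oxygen for nitrogen with NH2OH·HCl in pyridine at 80 °C, the known conversion of 3-alkoxy-2-methylpyran-4-ones into 1-hydroxypyridin-4-ones, should give (5S)-1-hydroxy-3,8,8-trimethoxy-2-methyl-5-octyl-5,6,7,8-tetrahydroquinolin-4(1H)-one F5.
- Methylation of the N–OH oxygen with MeI and K2CO3 in DMF brings the fallback back to the route at 17.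

**Step 7.** The second deprotonation at the methoxy-bearing carbon may be incomplete, the dianion may take a proton from the acetamide instead of adding to it, or acylation may occur at oxygen. The fallback sets out from 11 and uses a neutral nucleophile.
- One-pot double silylation (Me3SiOTf, Et3N, Et2O, 0 °C) should give the 1,3-bis(silyloxy)diene {[(3S)-6,6-dimethoxy-2-[2-methoxy-1-(trimethylsilyloxy)ethenyl]-3-octylcyclohex-1-en-1-yl]oxy}trimethylsilane F6.
- Acylation of F6 at its terminal carbon with acetyl chloride (CH2Cl2, −78 → 20 °C, then aqueous NaHCO3) is the known route from 1,3-bis(silyl enol ethers) to 1,3,5-tricarbonyl compounds; the fallback comes back to the route at 14.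

## Further compounds

F1 | step 5 | dioctylaluminium (3S)-6,6-dimethoxy-3-octylcyclohex-1-en-1-olate | CCCCCCCC[C@H]1CCC(OC)(OC)C(O[Al](CCCCCCCC)CCCCCCCC)=C1
F2 | step 5 | (5S)-2,2-dimethoxy-5-octylcyclohexan-1-one | CCCCCCCC[C@H]1CCC(OC)(OC)C(=O)C1
F3 | step 5 | lithium (3S)-6,6-dimethoxy-3-octylcyclohex-1-en-1-olate | CCCCCCCC[C@H]1CCC(OC)(OC)C(O[Li])=C1
F4 | step 8 | (5S)-3,8,8-trimethoxy-2-methyl-5-octyl-5,6,7,8-tetrahydro-4H-chromen-4-one | CCCCCCCC[C@H]1CCC(OC)(OC)c2c1c(=O)c(OC)c(C)o2
F5 | step 8 | (5S)-1-hydroxy-3,8,8-trimethoxy-2-methyl-5-octyl-5,6,7,8-tetrahydroquinolin-4(1H)-one | CCCCCCCC[C@H]1CCC(OC)(OC)c2c1c(=O)c(OC)c(C)n2O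
F6 | step 7 | {[(3S)-6,6-dimethoxy-2-[2-methoxy-1-(trimethylsilyloxy)ethenyl]-3-octylcyclohex-1-en-1-yl]oxy}trimethylsilane | CCCCCCCC[C@H]1CCC(OC)(OC)C(O[Si](C)(C)C)=C1C(O[Si](C)(C)C)=COC
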